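**Retrosynthetic overview**
- The butenolide is the only ring and is made first, on a cheap C11 carrier. The α-carbon of undec-10-enal 1 is joined to the keto carbon of ethyl pyruvate 2 (C3–C4 bond), and the adduct dehydrates and closes (ring O to C2) to the γ-hydroxybutenolide 5.
- Hydride at C5, the carbon that comes from the fatty chain, then gives butenolide 7. This copies the alkylcitrate logic: fatty α-carbon plus pyruvate keto group, dehydration to the maleic level, reduction of the fatty C1, lactone.
- The (S)-carbinol carbon comes from the chiral pool: the Grignard reagent of 6-bromohex-1-ene 8 opens (S)-propylene oxide 9 at CH2 and is acetylated in the flask to 12.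
- The last bond made (first disconnection) is C8–C9 of the side chain: cross-metathesis of 7 with 12, hydrogenated in the same flask, gives target 14.

Assumption: the stereocentre is (S) as read from the SMILES, and the presumed biosynthesis is taken to be the alkylcitrate (chaetomellic acid) pathway, in which the α-carbon of a C18 (S)-17-hydroxy fatty acyl thioester adds to the keto group of oxaloacetate/pyruvate, dehydration gives the 2-alkyl-3-methylmaleate, and the fatty carboxyl carbon is reduced and lactonises.

**Step 1**
Reactants: 1 undec-10-enal; 2 ethyl pyruvate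
Product: 5 5-hydroxy-3-methyl-4-(non-8-en-1-yl)furan-2(5H)-one, via silyl enol ether 3 (not isolated), via aldol adduct 4 (not isolated)
Conditions: 1 added to TMSOTf, Et3N, CH2Cl2, 0 °C; this solution added to 2·TiCl4 (1.5 equiv), CH2Cl2, −78 °C; then 2 M HCl, THF, 50 °C
Reagents that add atoms: water, O
Why: Proposed new method: because 1 is fully converted to enol silane 3 before it meets the TiCl4-chelated pyruvate, the fatty α-carbon is the only nucleophile and adds to the keto carbon (Mukaiyama aldol, mirroring the alkylcitrate synthase step); the β-hydroxy aldehyde 4 then loses water under acid and the formyl hydrate closes on the ester to the lactol, the closest known reaction being the morpholine/HCl condensation of aldehydes with glyoxylic acid to γ-hydroxybutenolides, and no stereocentre is kept (C5 is racemic and is removed in step 2).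

**Step 2**
Reactants: 5 5-hydroxy-3-methyl-4-(non-8-en-1-yl)furan-2(5H)-one
Product: 7 3-methyl-4-(non-8-en-1-yl)furan-2(5H)-one, via sodium hydroxy-enoate 6 (not isolated)
Conditions: NaBH4, MeOH, 0 °C to rt; then 2 M HCl, rt
Reagents that add atoms: none
Why: Borohydride reduction of a pseudo-acid: the lactol opens under the basic conditions to the (Z)-formyl carboxylate, only the aldehyde carbon (C5) is reduced, and acidification relactonises, so the carbonyl stays next to the methyl-bearing carbon.

**Step 3**
Reactants: 8 6-bromohex-1-ene; 9 (S)-2-methyloxirane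
Product: 12 (S)-non-8-en-2-yl acetate, via hex-5-en-1-ylmagnesium bromide 10 (not isolated), via magnesium alkoxide 11 (not isolated)
Conditions: Mg, THF, rt; CuI (10 mol %), 9, −30 to 0 °C; then Ac2O, DMAP (cat.), 0 °C to rt
Reagents that add atoms: acetic anhydride, CC(=O)OC(C)=O
Why: Copper-catalysed Grignard opening of the epoxide at the unsubstituted carbon leaves the C–O stereocentre of (S)-propylene oxide untouched (S retained, CIP order unchanged), and the magnesium alkoxide is O-acetylated in the flask.

**Step 4**
Reactants: 7 3-methyl-4-(non-8-en-1-yl)furan-2(5H)-one; 12 (S)-non-8-en-2-yl acetate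
Product: 14 (S)-16-(4-methyl-5-oxo-2,5-dihydrofuran-3-yl)hexadecan-2-yl acetate, via cross-metathesis alkene 13 (not isolated)
Conditions: 12 (3 equiv), Grubbs II (3 mol %), ClCH2CH2Cl, 45 °C; then H2 (7 bar), 70 °C
Reagents that add atoms: none
Why: Olefin cross-metathesis of two unhindered terminal alkenes (excess 12 drives 7 into the cross product), then hydrogenation of the new disubstituted alkene by the ruthenium residue under H2 (tandem metathesis–hydrogenation); the tetrasubstituted butenolide alkene and the remote acetate stereocentre are not touched.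

**Compound list**
1 | undec-10-enal | C=CCCCCCCCCC=O | starting material
2 | ethyl pyruvate (ethyl 2-oxopropanoate) | CCOC(=O)C(C)=O | starting material
3 | trimethyl(undeca-1,10-dien-1-yloxy)silane (E/Z mixture) | C=CCCCCCCCC=CO[Si](C)(C)C | intermediate
4 | ethyl 3-formyl-2-hydroxy-2-methyldodec-11-enoate (racemic, diastereomer mixture) | CCOC(=O)C(C)(O)C(C=O)CCCCCCCC=C | intermediate
5 | 5-hydroxy-3-methyl-4-(non-8-en-1-yl)furan-2(5H)-one (racemic at C5) | C=CCCCCCCCC1=C(C)C(=O)OC1O | intermediate
6 | sodium (Z)-4-hydroxy-2-methyl-3-(non-8-en-1-yl)but-2-enoate | OC/C(CCCCCCCC=C)=C(/C)C(=O)[O-].[Na+] | intermediate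
7 | 3-methyl-4-(non-8-en-1-yl)furan-2(5H)-one | C=CCCCCCCCC1=C(C)C(=O)OC1 | intermediate
8 | 6-bromohex-1-ene | C=CCCCCBr | starting material
9 | (S)-2-methyloxirane ((S)-propylene oxide) | C[C@H]1CO1 | starting material
10 | hex-5-en-1-ylmagnesium bromide | C=CCCCC[Mg]Br | intermediate
11 | bromomagnesium (S)-non-8-en-2-olate | C[C@H](O[Mg]Br)CCCCCC=C | intermediate
12 | (S)-non-8-en-2-yl acetate | CC(=O)O[C@@H](C)CCCCCC=C | intermediate
13 | (S)-16-(4-methyl-5-oxo-2,5-dihydrofuran-3-yl)hexadec-8-en-2-yl acetate (E/Z mixture) | CC(=O)O[C@@H](C)CCCCCC=CCCCCCCCC1=C(C)C(=O)OC1 | intermediate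
14 | (S)-16-(4-methyl-5-oxo-2,5-dihydrofuran-3-yl)hexadecan-2-yl acetate | CC(=O)O[C@@H](C)CCCCCCCCCCCCCCC1=C(C)C(=O)OC1 | target

**Totals**
Total step count: 4. Longest linear sequence: 3 steps (1 → 2 → 4).

**Steps most likely to fail, with fallbacks**

Step 1 is the most likely to fail. The risks are self-aldol of 1 while it is being silylated, addition of 3 to the aldehyde of 4, and an (E)-enal that does not close. The fallback sets out from 1 and 2 and comes back at 7, so 5 and step 2 are bypassed. It takes the fatty carbon to the acid level, so that its oxidation state distinguishes it from the pyruvate ester. Pinnick oxidation of 1 (NaClO2, NaH2PO4, 2-methylbut-2-ene) gives undec-10-enoic acid F1. Its dilithium enediolate (LDA, 2.1 equiv, THF, −78 °C) adds to 2 to give 4-ethoxy-3-hydroxy-3-methyl-2-(non-8-en-1-yl)-4-oxobutanoic acid F2. Only the free acid is reduced, through its acyl imidazolide (CDI, THF; then NaBH4, H2O, 0 °C), and the new primary alcohol closes on the ethyl ester to 3-hydroxy-3-methyl-4-(non-8-en-1-yl)dihydrofuran-2(3H)-one F3. SOCl2/pyridine, then DBU to bring any exocyclic alkene into the ring, gives 7.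

Step 4 is next. The risks are a statistical mixture with both homodimers, Ru–H double-bond migration that gives chain-shortened homologues, and slow hydrogenation by the spent catalyst. The fallback sets out from 7 and 9 and comes back at 14. It replaces metathesis by an alkyl–alkyl Suzuki coupling, which leaves no alkene to reduce. Epoxide 9 is opened with commercial but-3-en-1-ylmagnesium bromide (CuI cat.) and acetylated in the flask to (S)-hept-6-en-2-yl acetate F4. 9-BBN-H converts this into (S)-7-(9-borabicyclo[3.3.1]nonan-9-yl)heptan-2-yl acetate F5. Radical anti-Markovnikov addition of HBr (HBr, AIBN, hexane) to 7 gives 4-(9-bromononyl)-3-methylfuran-2(5H)-one F6. Coupling of F5 with F6 (Pd(OAc)2, PCy3, K3PO4·H2O, THF, rt) gives 14 directly (9 + 5 CH2 = 14).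

Step 3 is third. The risks are cyclisation of the hex-5-enyl radical during Grignard formation, bromohydrin formation from magnesium bromide and the epoxide, and loss of the volatile product. The fallback sets out from 8 and comes back at 12. It sets the stereocentre by enzymatic reduction instead of taking it from the epoxide. Bromide 8 alkylates ethyl acetoacetate (NaOEt, EtOH) to ethyl 2-acetyloct-7-enoate F7. NaOH, then H3O+ and heat, gives non-8-en-2-one F8. An (S)-selective (Prelog) alcohol dehydrogenase with i-PrOH recycling gives (S)-non-8-en-2-ol F9. Ac2O, pyridine and DMAP give 12.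

**Further compounds**
F1 | step 1 | undec-10-enoic acid | C=CCCCCCCCCC(=O)O
F2 | step 1 | 4-ethoxy-3-hydroxy-3-methyl-2-(non-8-en-1-yl)-4-oxobutanoic acid (racemic, diastereomer mixture) | CCOC(=O)C(C)(O)C(CCCCCCCC=C)C(=O)O
F3 | step 1 | 3-hydroxy-3-methyl-4-(non-8-en-1-yl)dihydrofuran-2(3H)-one (racemic, diastereomer mixture) | CC1(O)C(CCCCCCCC=C)COC1=O
F4 | step 4 | (S)-hept-6-en-2-yl acetate | CC(=O)O[C@@H](C)CCCC=C
F5 | step 4 | (S)-7-(9-borabicyclo[3.3.1]nonan-9-yl)heptan-2-yl acetate | CC(=O)O[C@@H](C)CCCCCB1C2CCCC1CCC2
F6 | step 4 | 4-(9-bromononyl)-3-methylfuran-2(5H)-one | CC1=C(CCCCCCCCCBr)COC1=O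
F7 | step 3 | ethyl 2-acetyloct-7-enoate (racemic) | CCOC(=O)C(C(C)=O)CCCCC=C
F8 | step 3 | non-8-en-2-one | CC(=O)CCCCCC=C
F9 | step 3 | (S)-non-8-en-2-ol | C[C@H](O)CCCCCC=C
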